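**Plan**
The target is read as four flavan units, D–A–B–C: epicatechin (D)-(4β→6)-epiafzelechin (A)-(4β→8)-epicatechin (B)-(4β→6)-epicatechin (C).
Retrosynthesis: (1) remove all benzyl-type ethers and four blocking bromines; (2) cut, in one operation, the C2–C3 bond of the pyran ring of unit B and the B-C4–C-C6 bond, which gives a D–A-substituted 2-aryl-2,3-dihydrobenzofuran-3-carbaldehyde and an 8-bromoepicatechin ether; (3) cut A-C4–B-C8; (4) cut D-C4–A-C6.
Forward: the heterocycles of D, A and C are bought as flavans; D is joined to A, the dimer to the dihydrobenzofuran, and the five-membered ring is expanded last, unit C entering in the same operation.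
Enabling feature: the phloroglucinol ring of unit B (O1, O5, O7 ortho/para to C4) makes C4 a strongly stabilised benzylic cation, so the activated exocyclic formyl carbon (the future C3) can pull C2 over from the benzylic ring carbon.
Stereochemistry: D, A and C come from (−)-epicatechin and (−)-epiafzelechin; C2 of B from a catalytic asymmetric C–H insertion, with C3 and C4 of B relayed from it in the key step; each interflavan bond is 4β by attack anti to the 3-oxygen.

Key step: step 18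

Remark: (−)-epiafzelechin (6) and 3,4-bis(benzyloxy)benzyl chloride (13) are taken as purchasable catalogue compounds.
Remark: Rh2(PTTL)4 is used as the enantiomer that gives the (2S) ether carbon in step 14.

Step 1
Reactants: 1 (−)-epicatechin
Product: 2 5,7,3',4'-tetra-O-benzyl-(−)-epicatechin
Conditions: BnBr, K2CO3, DMF, 0 °C → rt
Reagents that add atoms: benzyl bromide, BrCc1ccccc1
Why: Williamson ether synthesis, in which the four phenols are alkylated under carbonate conditions while the secondary 3-OH stays free, as is usual for flavan-3-ols.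

Step 2
Reactants: 2 5,7,3',4'-tetra-O-benzyl-(−)-epicatechin
Product: 3 8-bromo-5,7,3',4'-tetra-O-benzyl-(−)-epicatechin
Conditions: NBS (1.0 equiv), CH2Cl2, −78 °C → rt
Reagents that add atoms: N-bromosuccinimide, BrN1C(=O)CCC1=O
Why: electrophilic aromatic bromination, which in 5,7-di-O-benzyl flavans should take the more accessible C8 and so leaves C6 as the only ring carbon through which this unit can later react.

Step 3
Reactants: 2 5,7,3',4'-tetra-O-benzyl-(−)-epicatechin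
Product: 4 (2R,3R,4S)-4β-(2-ethoxyethoxy)-5,7,3',4'-tetra-O-benzylepicatechin
Conditions: DDQ, 2-ethoxyethanol, CH2Cl2, rt
Reagents that add atoms: 2-ethoxyethanol, CCOCCO
Why: DDQ benzylic oxidation (hydride abstraction from C4 of the electron-rich chroman) with capture of the cation by the alcohol anti to the 3-hydroxyl, the usual C4 activation of benzylated flavan-3-ols.

Step 4
Reactants: 4 4β-(2-ethoxyethoxy)-5,7,3',4'-tetra-O-benzylepicatechin
Product: 5 6,8-dibromo-4β-(2-ethoxyethoxy)-5,7,3',4'-tetra-O-benzylepicatechin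
Conditions: NBS (2.2 equiv), CH2Cl2, 0 °C → rt
Reagents that add atoms: N-bromosuccinimide, BrN1C(=O)CCC1=O
Why: electrophilic bromination of both free phloroglucinol positions leaves the future electrophile without a nucleophilic ring carbon, so it cannot self-condense in step 9.

Step 5
Reactants: 6 (−)-epiafzelechin
Product: 7 5,7,4'-tri-O-benzyl-(−)-epiafzelechin
Conditions: BnBr, K2CO3, DMF, 0 °C → rt
Reagents that add atoms: benzyl bromide, BrCc1ccccc1
Why: Williamson ether synthesis of the three phenols, the 3-OH staying free.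

Step 6
Reactants: 7 5,7,4'-tri-O-benzyl-(−)-epiafzelechin
Product: 8 (2R,3R,4S)-4β-(2-ethoxyethoxy)-5,7,4'-tri-O-benzylepiafzelechin
Conditions: DDQ, 2-ethoxyethanol, CH2Cl2, rt
Reagents that add atoms: 2-ethoxyethanol, CCOCCO
Why: DDQ benzylic oxidation at C4 with anti capture by the alcohol, as in step 3.

Step 7
Reactants: 8 4β-(2-ethoxyethoxy)-5,7,4'-tri-O-benzylepiafzelechin
Product: 9 8-bromo-4β-(2-ethoxyethoxy)-5,7,4'-tri-O-benzylepiafzelechin
Conditions: NBS (1.0 equiv), CH2Cl2, −78 °C → 0 °C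
Reagents that add atoms: N-bromosuccinimide, BrN1C(=O)CCC1=O
Why: electrophilic bromination at the more accessible C8, which blocks it so that unit A can be arylated only at C6.

Step 8
Reactants: 9 8-bromo-4β-(2-ethoxyethoxy)-5,7,4'-tri-O-benzylepiafzelechin
Product: 10 (2R,3S,4S)-8-bromo-4β-[(2,6-dimethylphenyl)sulfanyl]-5,7,4'-tri-O-benzylepiafzelechin
Conditions: 2,6-dimethylbenzenethiol, BF3·OEt2, CH2Cl2, −78 °C
Reagents that add atoms: 2,6-dimethylbenzenethiol, Cc1cccc(C)c1S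
Why: Lewis-acid exchange of the C4 alkoxy group for the thiol through the flavan-4-yl cation (SN1, attack anti to the 3-OH) gives a 4β-sulfide that is inert to hard Lewis acids and is activated later by a thiophile (orthogonal activation).

Step 9
Reactants: 5 6,8-dibromo-4β-(2-ethoxyethoxy)-tetra-O-benzylepicatechin; 10 8-bromo-4β-arylsulfanyl-tri-O-benzylepiafzelechin
Product: 11 [6,8-dibromo-tetra-O-benzylepicatechin]-(4β→6)-[8-bromo-4β-(2,6-dimethylphenylsulfanyl)-tri-O-benzylepiafzelechin]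
Conditions: BF3·OEt2, 4 Å MS, CH2Cl2, −78 → −20 °C
Reagents that add atoms: none
Why: Friedel–Crafts interflavan coupling in which BF3 ionises only the C4–O bond of 5 and the cation is attacked by the single free ring carbon (C6) of 10 anti to the 3-hydroxyl, giving the 3,4-trans (4β→6) bond while the C4–S bond survives.

Step 10
Reactants: 12 2,4,6-trihydroxybenzaldehyde; 13 3,4-bis(benzyloxy)benzyl chloride
Product: 14 2,4,6-tris{[3,4-bis(benzyloxy)phenyl]methoxy}benzaldehyde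
Conditions: 13 (3.3 equiv in all), K2CO3, n-Bu4NI (cat.), DMF, 60 °C
Reagents that add atoms: 3,4-bis(benzyloxy)benzyl chloride, ClCc1ccc(OCc2ccccc2)c(OCc2ccccc2)c1
Why: threefold Williamson etherification with three equivalents of the one chloride, of which one copy later supplies C2 and the catechol ring of unit B and the other two serve as hydrogenolysable phenol protecting groups, keeps the arene symmetric so that the two ortho ether methylenes are identical in the later C–H insertion.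

Step 11
Reactants: 14 2,4,6-tris{[3,4-bis(benzyloxy)phenyl]methoxy}benzaldehyde
Product: 15 2-(2-methoxyethenyl)-1,3,5-tris{[3,4-bis(benzyloxy)phenyl]methoxy}benzene (E/Z mixture)
Conditions: Ph3P(CH2OMe)Cl, KOt-Bu, THF, 0 °C → rt
Reagents that add atoms: (methoxymethyl)triphenylphosphonium chloride, COC[P+](c1ccccc1)(c1ccccc1)c1ccccc1.[Cl-]
Why: Wittig methoxymethylenation of the aldehyde gives the one-carbon-homologated enol ether.

Step 12
Reactants: 15 enol ether
Product: 16 methyl 2-(2,4,6-tris{[3,4-bis(benzyloxy)phenyl]methoxy}phenyl)acetate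
Conditions: C5H5NH[CrO3Cl] (pyridinium chlorochromate), NaOAc, CH2Cl2, rt
Reagents that add atoms: pyridinium chlorochromate, [O-][Cr](=O)(=O)Cl.c1cc[nH+]cc1
Why: oxidation of an enol ether to the ester by chlorochromate converts the homologated enol ether directly into the arylacetate.

Step 13
Reactants: 16 methyl arylacetate
Product: 17 methyl 2-diazo-2-(2,4,6-tris{[3,4-bis(benzyloxy)phenyl]methoxy}phenyl)acetate
Conditions: 4-acetamidobenzenesulfonyl azide, DBU, MeCN, 0 °C → rt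
Reagents that add atoms: 4-acetamidobenzenesulfonyl azide, CC(=O)Nc1ccc(cc1)S(=O)(=O)N=[N+]=[N-]
Why: Regitz diazo transfer to the benzylic, ester-activated methylene gives the donor/acceptor aryldiazoacetate.

Step 14
Reactants: 17 aryldiazoacetate
Product: 18 methyl (2S,3R)-cis-2-[3,4-bis(benzyloxy)phenyl]-4,6-bis{[3,4-bis(benzyloxy)phenyl]methoxy}-2,3-dihydro-1-benzofuran-3-carboxylate
Conditions: the appropriate enantiomer of Rh2(PTTL)4 (dirhodium tetrakis[N-phthaloyl-tert-leucinate], 1 mol %), toluene, −60 °C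
Reagents that add atoms: none
Why: intramolecular 1,5 C–H insertion of the dirhodium carbenoid into the electron-rich benzylic methylene of an ortho ether (both ortho sites equivalent by symmetry) closes the dihydrobenzofuran, the chiral carboxylate ligands setting the ether carbon C2 and the kinetic product being the cis ester.

Step 15
Reactants: 18 cis ester
Product: 19 methyl (2S,3S)-trans-2-[3,4-bis(benzyloxy)phenyl]-4,6-bis{[3,4-bis(benzyloxy)phenyl]methoxy}-2,3-dihydro-1-benzofuran-3-carboxylate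
Conditions: NaOMe (0.5 equiv), MeOH/THF, rt
Reagents that add atoms: none
Why: base-mediated epimerisation through the ester enolate moves only C3 and gives the more stable trans ester, C2 being untouched.

Step 16
Reactants: 11 D–A dimer 4β-sulfide; 19 trans dihydrobenzofuran ester
Product: 20 D–A dimer joined through A-C4 (4β) to C7 of the trans dihydrobenzofuran methyl ester (trimer ester)
Conditions: N-iodosuccinimide, 4 Å MS, CH2Cl2, −78 → −20 °C
Reagents that add atoms: none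
Why: thiophilic activation of the C4–S bond gives the flavan-4-yl cation of unit A (orthogonal to the BF3 step), which is trapped in a Friedel–Crafts alkylation by C7 of 19 (the less hindered phloroglucinol position, the counterpart of C8 of a flavan) anti to the 3-hydroxyl, that is 4β.

Step 17
Reactants: 20 trimer ester
Product: 21 trimer aldehyde (D–A dimer 4β-linked to C7 of the (2S,3S)-trans-2-aryl-2,3-dihydrobenzofuran-3-carbaldehyde)
Conditions: i-Bu2AlH (4 equiv), CH2Cl2, −78 °C; MeOH, then aq. potassium sodium tartrate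
Reagents that add atoms: none
Why: partial reduction of the methyl ester by i-Bu2AlH at −78 °C, where the aluminium hemiacetal persists until work-up, gives the aldehyde, the excess hydride covering the two free hydroxyls.

Step 18
Reactants: 21 trimer aldehyde; 3 8-bromo-5,7,3',4'-tetra-O-benzyl-(−)-epicatechin
Product: 23 fully protected tetrabromo tetramer D-(4β→6)-A-(4β→8)-B-(4β→6)-C, via flavan-4-yl cation 22 (not isolated)
Conditions: 3 (5 equiv), BF3·OEt2 (3 equiv), 4 Å MS, CH2Cl2, −78 → −20 °C; aq. NaHCO3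
Reagents that add atoms: none
Why: Proposed new method: BF3 binds the formyl oxygen of 21, and the benzofuran C2–C3 σ bond, aligned with the carbonyl π* orbital, shifts from the benzylic ring carbon to the formyl carbon (a pinacol-type 1,2-alkyl shift onto an activated carbonyl, the first half of an aldehyde–ketone rearrangement). This inserts the formyl carbon between C2 and the benzylic carbon, so the five-membered ring O1–C2–C3–C3a–C7a becomes the six-membered pyran ring by 1,2-migration (ring expansion, not a cyclisation), and the charge is left on the former benzofuran C3, now flavan C4, as the O1/O5/O7-stabilised benzylic cation 22, which C6 of 3 then takes in a Friedel–Crafts alkylation of the kind known for flavan-4-yl cations. The closest known reaction types are the Wagner–Meerwein ring expansion of cyclopentylcarbinyl cations and the acid-promoted aldehyde–ketone rearrangement, in which the group migrates whose shift leaves the better-stabilised cation. C2 migrates with retention and so becomes flavan C2 unchanged, while the new C3 is set by the face of the formyl group that receives C2: in the trans aldehyde the bulky O–BF3 group should point away from the benzo ring (formyl hydrogen over the ring), which places the 3-oxygen cis to the 2-aryl group. C4 is set by attack of the arene anti to the 3-O–BF3 group (3,4-trans, 4β). The step needs C2 to migrate in preference to the electron-rich benzo ring (aryl bridging leads only to a β-oxygenated secondary cation, C2 migration to the trioxygenated benzylic cation), no loss of the benzylic proton (aprotic, base-free, cold), and attack of 3 through C6 (C8 carries bromine, the arenes of D and A are blocked, and excess 3 outcompetes the one hindered free position of the trimer).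

Step 19
Reactants: 23 fully protected tetrabromo tetramer
Product: 24 epicatechin-(4β→6)-epiafzelechin-(4β→8)-epicatechin-(4β→6)-epicatechin (target)
Conditions: H2 (1 atm), Pd(OH)2/C, Et3N, THF/MeOH/H2O, rt
Reagents that add atoms: none
Why: hydrogenolysis cleaves the benzylic C–O bonds of the seventeen benzyl and two 3,4-dioxygenated benzyl ethers and, with Et3N as HBr scavenger, the four aryl C–Br bonds, without touching the interflavan bonds or the stereocentres.

**Compound list**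
1 | (−)-epicatechin, (2R,3R)-2-(3,4-dihydroxyphenyl)chromane-3,5,7-triol | Oc1ccc([C@H]2Oc3cc(O)cc(O)c3C[C@H]2O)cc1O | starting material
2 | 5,7,3',4'-tetra-O-benzyl-(−)-epicatechin | c6ccccc6COc1ccc([C@H]2Oc3cc(OCc6ccccc6)cc(OCc6ccccc6)c3C[C@H]2O)cc1OCc6ccccc6 | intermediate
3 | 8-bromo-5,7,3',4'-tetra-O-benzyl-(−)-epicatechin | c6ccccc6COc1ccc([C@H]2Oc3c(Br)c(OCc6ccccc6)cc(OCc6ccccc6)c3C[C@H]2O)cc1OCc6ccccc6 | intermediate
4 | (2R,3R,4S)-4β-(2-ethoxyethoxy)-5,7,3',4'-tetra-O-benzylepicatechin | c6ccccc6COc1ccc([C@H]2Oc3cc(OCc6ccccc6)cc(OCc6ccccc6)c3[C@H](OCCOCC)[C@H]2O)cc1OCc6ccccc6 | intermediate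
5 | 6,8-dibromo-4β-(2-ethoxyethoxy)-5,7,3',4'-tetra-O-benzylepicatechin | c6ccccc6COc1ccc([C@H]2Oc3c(Br)c(OCc6ccccc6)c(Br)c(OCc6ccccc6)c3[C@H](OCCOCC)[C@H]2O)cc1OCc6ccccc6 | intermediate
6 | (−)-epiafzelechin, (2R,3R)-2-(4-hydroxyphenyl)chromane-3,5,7-triol | Oc1ccc([C@H]2Oc3cc(O)cc(O)c3C[C@H]2O)cc1 | starting material
7 | 5,7,4'-tri-O-benzyl-(−)-epiafzelechin | c6ccccc6COc1ccc([C@H]2Oc3cc(OCc6ccccc6)cc(OCc6ccccc6)c3C[C@H]2O)cc1 | intermediate
8 | (2R,3R,4S)-4β-(2-ethoxyethoxy)-5,7,4'-tri-O-benzylepiafzelechin | c6ccccc6COc1ccc([C@H]2Oc3cc(OCc6ccccc6)cc(OCc6ccccc6)c3[C@H](OCCOCC)[C@H]2O)cc1 | intermediate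
9 | 8-bromo-4β-(2-ethoxyethoxy)-5,7,4'-tri-O-benzylepiafzelechin | c6ccccc6COc1ccc([C@H]2Oc3c(Br)c(OCc6ccccc6)cc(OCc6ccccc6)c3[C@H](OCCOCC)[C@H]2O)cc1 | intermediate
10 | (2R,3S,4S)-8-bromo-4β-[(2,6-dimethylphenyl)sulfanyl]-5,7,4'-tri-O-benzylepiafzelechin | c6ccccc6COc1ccc([C@H]2Oc3c(Br)c(OCc6ccccc6)cc(OCc6ccccc6)c3[C@H](Sc3c(C)cccc3C)[C@H]2O)cc1 | intermediate
11 | [6,8-dibromo-5,7,3',4'-tetra-O-benzylepicatechin]-(4β→6)-[8-bromo-4β-(2,6-dimethylphenylsulfanyl)-5,7,4'-tri-O-benzylepiafzelechin] | c6ccccc6COc1ccc([C@H]2Oc3c(Br)c(OCc6ccccc6)c([C@H]4c5c(OCc6ccccc6)c(Br)c(OCc6ccccc6)c(Br)c5O[C@H](c5ccc(OCc6ccccc6)c(OCc6ccccc6)c5)[C@@H]4O)c(OCc6ccccc6)c3[C@H](Sc3c(C)cccc3C)[C@H]2O)cc1 | intermediate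
12 | 2,4,6-trihydroxybenzaldehyde | O=Cc1c(O)cc(O)cc1O | starting material
13 | 3,4-bis(benzyloxy)benzyl chloride | ClCc1ccc(OCc2ccccc2)c(OCc2ccccc2)c1 | starting material
14 | 2,4,6-tris{[3,4-bis(benzyloxy)phenyl]methoxy}benzaldehyde | O=Cc1c(OCc7ccc(OCc8ccccc8)c(OCc8ccccc8)c7)cc(OCc7ccc(OCc8ccccc8)c(OCc8ccccc8)c7)cc1OCc7ccc(OCc8ccccc8)c(OCc8ccccc8)c7 | intermediate
15 | 2-(2-methoxyethenyl)-1,3,5-tris{[3,4-bis(benzyloxy)phenyl]methoxy}benzene (E/Z mixture) | COC=Cc1c(OCc7ccc(OCc8ccccc8)c(OCc8ccccc8)c7)cc(OCc7ccc(OCc8ccccc8)c(OCc8ccccc8)c7)cc1OCc7ccc(OCc8ccccc8)c(OCc8ccccc8)c7 | intermediate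
16 | methyl 2-(2,4,6-tris{[3,4-bis(benzyloxy)phenyl]methoxy}phenyl)acetate | COC(=O)Cc1c(OCc7ccc(OCc8ccccc8)c(OCc8ccccc8)c7)cc(OCc7ccc(OCc8ccccc8)c(OCc8ccccc8)c7)cc1OCc7ccc(OCc8ccccc8)c(OCc8ccccc8)c7 | intermediate
17 | methyl 2-diazo-2-(2,4,6-tris{[3,4-bis(benzyloxy)phenyl]methoxy}phenyl)acetate | COC(=O)C(=[N+]=[N-])c1c(OCc7ccc(OCc8ccccc8)c(OCc8ccccc8)c7)cc(OCc7ccc(OCc8ccccc8)c(OCc8ccccc8)c7)cc1OCc7ccc(OCc8ccccc8)c(OCc8ccccc8)c7 | intermediate
18 | methyl (2S,3R)-cis-2-[3,4-bis(benzyloxy)phenyl]-4,6-bis{[3,4-bis(benzyloxy)phenyl]methoxy}-2,3-dihydro-1-benzofuran-3-carboxylate | c1(OCc7ccc(OCc8ccccc8)c(OCc8ccccc8)c7)cc(OCc7ccc(OCc8ccccc8)c(OCc8ccccc8)c7)c2c(c1)O[C@H](c1ccc(OCc6ccccc6)c(OCc6ccccc6)c1)[C@@H]2C(=O)OC | intermediate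
19 | methyl (2S,3S)-trans-2-[3,4-bis(benzyloxy)phenyl]-4,6-bis{[3,4-bis(benzyloxy)phenyl]methoxy}-2,3-dihydro-1-benzofuran-3-carboxylate | c1(OCc7ccc(OCc8ccccc8)c(OCc8ccccc8)c7)cc(OCc7ccc(OCc8ccccc8)c(OCc8ccccc8)c7)c2c(c1)O[C@H](c1ccc(OCc6ccccc6)c(OCc6ccccc6)c1)[C@H]2C(=O)OC | intermediate
20 | trimer ester: dimer of 11 (sulfide replaced) bonded through A-C4 (4β) to C7 of ester 19 | c6ccccc6COc1ccc([C@H]2Oc3c(Br)c(OCc6ccccc6)c([C@H]4c5c(OCc6ccccc6)c(Br)c(OCc6ccccc6)c(Br)c5O[C@H](c5ccc(OCc6ccccc6)c(OCc6ccccc6)c5)[C@@H]4O)c(OCc6ccccc6)c3[C@H](c3c(OCc7ccc(OCc8ccccc8)c(OCc8ccccc8)c7)cc(OCc7ccc(OCc8ccccc8)c(OCc8ccccc8)c7)c4c3O[C@H](c3ccc(OCc6ccccc6)c(OCc6ccccc6)c3)[C@H]4C(=O)OC)[C@H]2O)cc1 | intermediate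
21 | trimer aldehyde: as 20 with a (2S,3S)-trans-3-formyl group in place of the ester | c6ccccc6COc1ccc([C@H]2Oc3c(Br)c(OCc6ccccc6)c([C@H]4c5c(OCc6ccccc6)c(Br)c(OCc6ccccc6)c(Br)c5O[C@H](c5ccc(OCc6ccccc6)c(OCc6ccccc6)c5)[C@@H]4O)c(OCc6ccccc6)c3[C@H](c3c(OCc7ccc(OCc8ccccc8)c(OCc8ccccc8)c7)cc(OCc7ccc(OCc8ccccc8)c(OCc8ccccc8)c7)c4c3O[C@H](c3ccc(OCc6ccccc6)c(OCc6ccccc6)c3)[C@H]4C=O)[C@H]2O)cc1 | intermediate
22 | ring-expanded 2,3-cis-flavan-4-yl cation of unit B with 3-O–BF3 (zwitterion) | c6ccccc6COc1ccc([C@H]2Oc3c(Br)c(OCc6ccccc6)c([C@H]4c5c(OCc6ccccc6)c(Br)c(OCc6ccccc6)c(Br)c5O[C@H](c5ccc(OCc6ccccc6)c(OCc6ccccc6)c5)[C@@H]4O)c(OCc6ccccc6)c3[C@H](c3c(OCc7ccc(OCc8ccccc8)c(OCc8ccccc8)c7)cc(OCc7ccc(OCc8ccccc8)c(OCc8ccccc8)c7)c4c3O[C@H](c3ccc(OCc6ccccc6)c(OCc6ccccc6)c3)[C@H](O[B-](F)(F)F)[CH+]4)[C@H]2O)cc1 | intermediate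
23 | fully protected tetramer: D 6,8-dibromo tetra-O-benzyl; A 8-bromo tri-O-benzyl; B 3',4'-di-O-benzyl-5,7-bis-O-[3,4-bis(benzyloxy)benzyl]; C 8-bromo tetra-O-benzyl; all 3-OH free | c6ccccc6COc1ccc([C@H]2Oc3c(Br)c(OCc6ccccc6)c([C@H]4c5c(OCc6ccccc6)c(Br)c(OCc6ccccc6)c(Br)c5O[C@H](c5ccc(OCc6ccccc6)c(OCc6ccccc6)c5)[C@@H]4O)c(OCc6ccccc6)c3[C@H](c3c(OCc7ccc(OCc8ccccc8)c(OCc8ccccc8)c7)cc(OCc7ccc(OCc8ccccc8)c(OCc8ccccc8)c7)c4c3O[C@H](c3ccc(OCc6ccccc6)c(OCc6ccccc6)c3)[C@H](O)[C@H]4c3c(OCc6ccccc6)c(Br)c4c(c3OCc6ccccc6)C[C@@H](O)[C@@H](c3ccc(OCc6ccccc6)c(OCc6ccccc6)c3)O4)[C@H]2O)cc1 | intermediate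
24 | epicatechin-(4β→6)-epiafzelechin-(4β→8)-epicatechin-(4β→6)-epicatechin | Oc1ccc([C@H]2Oc3cc(O)c([C@H]4c5c(O)cc(O)cc5O[C@H](c5ccc(O)c(O)c5)[C@@H]4O)c(O)c3[C@H](c3c(O)cc(O)c4c3O[C@H](c3ccc(O)c(O)c3)[C@H](O)[C@H]4c3c(O)cc4c(c3O)C[C@@H](O)[C@@H](c3ccc(O)c(O)c3)O4)[C@H]2O)cc1 | target

**Totals and risks**
Total step count: 19. Longest linear sequence: 10 steps (12 → 14 → 15 → 16 → 17 → 18 → 19 → 20 → 21 → 23 → 24).

Step 18 (proposed new method) is the most likely to fail. The electron-rich benzo ring may migrate instead of C2, leading on to a flavanone. The benzylic proton next to the activated formyl group may be lost, with aromatisation to a benzofuran. The arene may also add directly to the aldehyde, or the 3,4-dioxygenated benzyl ethers may ionise under BF3. The fallback builds unit B from epicatechin by known chemistry. It sets out from 11 and 2: N-iodosuccinimide activation of 11 in the presence of excess 2 should give, by attack through C8 of 2, the perbenzylated tribromo trimer F1. DDQ with 2-ethoxyethanol should then oxidise C4 of its lowest unit to the 4β-(2-ethoxyethoxy) trimer F2. BF3·OEt2 coupling of F2 with excess 3 through C6 should give the perbenzylated tetrabromo tetramer F3, and hydrogenolysis as in step 19 returns to the route at 24.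

Step 9 comes second. Ionisation of the doubly brominated electrophile may be slow, and so may attack at C6 of 10, which is flanked by two benzyloxy groups and lies next to the bulky 4β-arylsulfanyl group; stalling or decomposition would follow. The fallback moves the C4 activation of unit A to after the coupling. It sets out from 7 and 5: NBS on 7 gives 8-bromo-5,7,4'-tri-O-benzylepiafzelechin F4. Its less hindered C6 is coupled with 5 under BF3·OEt2 to the dimer F5, which has a C4 methylene in unit A. DDQ with 2-ethoxyethanol converts F5 into the dimer 4β-(2-ethoxyethoxy) ether F6, and BF3·OEt2 coupling of F6 with 19 comes back to the route at 20.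

Step 17 comes third. Over-reduction of the ester to the primary alcohol, or incomplete conversion on a substrate with two free hydroxyls, may spoil the partial reduction. The fallback sets out from 20: LiBH4 in THF reduces the ester fully to the trimer primary alcohol F7. Chemoselective oxidation of the primary alcohol with TEMPO and PhI(OAc)2, which should leave the hindered secondary 3-hydroxyls untouched, comes back to the route at 21.

**Further compounds**
F1 | step 18 | [6,8-dibromo-tetra-O-benzylepicatechin]-(4β→6)-[8-bromo-tri-O-benzylepiafzelechin]-(4β→8)-[5,7,3',4'-tetra-O-benzylepicatechin] | c6ccccc6COc1ccc([C@H]2Oc3c(Br)c(OCc6ccccc6)c([C@H]4c5c(OCc6ccccc6)c(Br)c(OCc6ccccc6)c(Br)c5O[C@H](c5ccc(OCc6ccccc6)c(OCc6ccccc6)c5)[C@@H]4O)c(OCc6ccccc6)c3[C@H](c3c(OCc6ccccc6)cc(OCc6ccccc6)c4c3O[C@H](c3ccc(OCc6ccccc6)c(OCc6ccccc6)c3)[C@H](O)C4)[C@H]2O)cc1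
F2 | step 18 | trimer F1 carrying a 4β-(2-ethoxyethoxy) group on its lowest unit | c6ccccc6COc1ccc([C@H]2Oc3c(Br)c(OCc6ccccc6)c([C@H]4c5c(OCc6ccccc6)c(Br)c(OCc6ccccc6)c(Br)c5O[C@H](c5ccc(OCc6ccccc6)c(OCc6ccccc6)c5)[C@@H]4O)c(OCc6ccccc6)c3[C@H](c3c(OCc6ccccc6)cc(OCc6ccccc6)c4c3O[C@H](c3ccc(OCc6ccccc6)c(OCc6ccccc6)c3)[C@H](O)[C@H]4OCCOCC)[C@H]2O)cc1
F3 | step 18 | perbenzylated tetrabromo tetramer (all phenols as benzyl ethers; bromine at D-6, D-8, A-8, C-8) | c6ccccc6COc1ccc([C@H]2Oc3c(Br)c(OCc6ccccc6)c([C@H]4c5c(OCc6ccccc6)c(Br)c(OCc6ccccc6)c(Br)c5O[C@H](c5ccc(OCc6ccccc6)c(OCc6ccccc6)c5)[C@@H]4O)c(OCc6ccccc6)c3[C@H](c3c(OCc6ccccc6)cc(OCc6ccccc6)c4c3O[C@H](c3ccc(OCc6ccccc6)c(OCc6ccccc6)c3)[C@H](O)[C@H]4c3c(OCc6ccccc6)c(Br)c4c(c3OCc6ccccc6)C[C@@H](O)[C@@H](c3ccc(OCc6ccccc6)c(OCc6ccccc6)c3)O4)[C@H]2O)cc1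
F4 | step 9 | 8-bromo-5,7,4'-tri-O-benzyl-(−)-epiafzelechin | c6ccccc6COc1ccc([C@H]2Oc3c(Br)c(OCc6ccccc6)cc(OCc6ccccc6)c3C[C@H]2O)cc1
F5 | step 9 | [6,8-dibromo-tetra-O-benzylepicatechin]-(4β→6)-[8-bromo-tri-O-benzylepiafzelechin] | c6ccccc6COc1ccc([C@H]2Oc3c(Br)c(OCc6ccccc6)c([C@H]4c5c(OCc6ccccc6)c(Br)c(OCc6ccccc6)c(Br)c5O[C@H](c5ccc(OCc6ccccc6)c(OCc6ccccc6)c5)[C@@H]4O)c(OCc6ccccc6)c3C[C@H]2O)cc1
F6 | step 9 | dimer F5 carrying a 4β-(2-ethoxyethoxy) group on the epiafzelechin unit | c6ccccc6COc1ccc([C@H]2Oc3c(Br)c(OCc6ccccc6)c([C@H]4c5c(OCc6ccccc6)c(Br)c(OCc6ccccc6)c(Br)c5O[C@H](c5ccc(OCc6ccccc6)c(OCc6ccccc6)c5)[C@@H]4O)c(OCc6ccccc6)c3[C@H](OCCOCC)[C@H]2O)cc1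
F7 | step 17 | trimer primary alcohol: as 20 with a 3-hydroxymethyl group in place of the ester | c6ccccc6COc1ccc([C@H]2Oc3c(Br)c(OCc6ccccc6)c([C@H]4c5c(OCc6ccccc6)c(Br)c(OCc6ccccc6)c(Br)c5O[C@H](c5ccc(OCc6ccccc6)c(OCc6ccccc6)c5)[C@@H]4O)c(OCc6ccccc6)c3[C@H](c3c(OCc7ccc(OCc8ccccc8)c(OCc8ccccc8)c7)cc(OCc7ccc(OCc8ccccc8)c(OCc8ccccc8)c7)c4c3O[C@H](c3ccc(OCc6ccccc6)c(OCc6ccccc6)c3)[C@H]4CO)[C@H]2O)cc1
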